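**Assumptions (one line each)**
- The SMILES is read as the all-trans (exo-type) adduct, 5-[(1R,5S,6R)-6-(2,4-dihydroxybenzoyl)-5-(2,4-dihydroxyphenyl)-3-methylcyclohex-2-en-1-yl]-2,4-dihydroxybenzaldehyde.
- 5-Bromo-2,4-dihydroxybenzaldehyde is bought; if not, it is made by Br2/AcOH bromination of 2,4-dihydroxybenzaldehyde.
- (S)-VANOL is assumed to give the (5S,6R) series, by analogy with related 2'-hydroxychalcone cycloadditions. I could not confirm this sense from memory, so it must be checked on the first run (chiral HPLC/CD); if it is the antipode, use commercial (R)-VANOL with no other change.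

**Retrosynthetic overview**
1. Target 14 ⇐ one-pot removal of three allyl ethers and two acetates from adduct 13.
2. The cyclohexene (the only ring formed) ⇐ exo-selective, chiral-borate-promoted Diels–Alder of 2'-hydroxychalcone 6 (dienophile) with aryl diene 12; all three stereocentres are set here.
3. Chalcone 6 ⇐ Claisen–Schmidt condensation of allyl-protected acetophenone 5 and aldehyde 3.
4. Diene 12 ⇐ dehydration of the Heck product of bromo-aldehyde 9 with 2-methyl-3-buten-2-ol.

**Route**

Step 1
Reactants: 1 (2,4-dihydroxybenzaldehyde), 2 (allyl bromide)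
Product: 3, 2,4-bis(allyloxy)benzaldehyde
Conditions: allyl bromide (2.5 equiv), K2CO3, DMF, 60 °C
Reagents that add atoms: allyl bromide, C=CCBr
Why: Williamson etherification of both phenols; allyl ethers survive the later KOH condensation and come off under neutral/basic Pd(0) conditions, avoiding acid.

Step 2
Reactants: 4 (2',4'-dihydroxyacetophenone), 2 (allyl bromide)
Product: 5, 1-[4-(allyloxy)-2-hydroxyphenyl]ethan-1-one
Conditions: allyl bromide (1.1 equiv), K2CO3 (1.2 equiv), acetone, reflux
Reagents that add atoms: allyl bromide, C=CCBr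
Why: Selective Williamson etherification of the 4-OH, because the 2-OH is hydrogen-bonded to the ketone and much less nucleophilic; the free 2-OH is needed later for boron chelation.

Step 3
Reactants: 3, 5
Product: 6, (E)-1-[4-(allyloxy)-2-hydroxyphenyl]-3-[2,4-bis(allyloxy)phenyl]prop-2-en-1-one
Conditions: 50% aq KOH, EtOH, rt, 24–48 h; then cold dilute HCl to pH ~4, filter
Reagents that add atoms: none
Why: Claisen–Schmidt aldol condensation; E1cB dehydration gives the thermodynamic E-enone.

Step 4
Reactants: 7 (5-bromo-2,4-dihydroxybenzaldehyde), 8 (acetic anhydride)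
Product: 9, 4-bromo-6-formyl-1,3-phenylene diacetate (5-bromo-2,4-diacetoxybenzaldehyde)
Conditions: Ac2O, pyridine, DMAP (cat.), CH2Cl2, 0 °C → rt
Reagents that add atoms: acetic anhydride, CC(=O)OC(C)=O
Why: Phenol acylation; the acetates make the aryl bromide less electron-rich for Pd insertion and later stop the salicylaldehyde OH/CHO pair from competing for boron.

Step 5
Reactants: 9, 10 (2-methyl-3-buten-2-ol)
Product: 11, 4-formyl-6-[(E)-3-hydroxy-3-methylbut-1-en-1-yl]-1,3-phenylene diacetate
Conditions: Pd(OAc)2 (5 mol %), P(o-tol)3 (10 mol %), Et3N, dry DMF, 90 °C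
Reagents that add atoms: 2-methyl-3-buten-2-ol, C=CC(C)(C)O
Why: Mizoroki–Heck arylation at the terminal alkene carbon; syn β-hydride elimination gives the E-styrene, and the tertiary carbinol cannot isomerise to a carbonyl.

Step 6
Reactants: 11
Product: 12, 4-formyl-6-[(E)-3-methylbuta-1,3-dien-1-yl]-1,3-phenylene diacetate
Conditions: MsCl, Et3N, CH2Cl2, −20 → 0 °C; add BHT, store cold, use at once
Reagents that add atoms: none
Why: Sulfonylation/elimination of the tertiary allylic alcohol; only the methyl hydrogens can be lost, so the conjugated 3-methyl-1,3-diene forms with the E-styrenyl bond intact.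

Step 7
Reactants: 6 (1 equiv), 12 (2.5 equiv)
Product: 13, 4-[(1R,5S,6R)-6-[4-(allyloxy)-2-hydroxybenzoyl]-5-[2,4-bis(allyloxy)phenyl]-3-methylcyclohex-2-en-1-yl]-6-formyl-1,3-phenylene diacetate
Conditions: (S)-VANOL, BH3·THF, AcOH (1.5 equiv each), THF, rt, then evaporate to dryness (no B–H left); add 6 and 12, PhCF3, rt → 40 °C, 24–48 h; aq NaHCO3 workup; SiO2 then prep-HPLC to remove the endo isomer
Reagents that add atoms: none
Why: Chiral-borate-promoted Diels–Alder in which the 2'-OH/C=O chelate activates the enone and the VANOL wall blocks one face (setting 5S,6R absolute), the E-enone fixes the 5,6-trans relationship, exo approach gives the 1,6-trans relationship, and the diene's largest HOMO coefficient at CH2 bonds to the enone β-carbon; the exo/endo ratio is substrate-dependent (from about 1:1 up to strongly exo in related cases), so separation is planned for.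

Step 8
Reactants: 13
Product: 14, 5-[(1R,5S,6R)-6-(2,4-dihydroxybenzoyl)-5-(2,4-dihydroxyphenyl)-3-methylcyclohex-2-en-1-yl]-2,4-dihydroxybenzaldehyde (target)
Conditions: Pd(PPh3)4 (10 mol %), K2CO3 (8 equiv), degassed MeOH, rt → 40 °C, Ar; quench with pH 6 phosphate buffer; Sephadex LH-20 or RP-HPLC
Reagents that add atoms: none
Why: Tsuji–Trost deallylation (methanol/methoxide traps the π-allyl) with concurrent acetate methanolysis; no acid is used, so the known ketalisation of the free phenol onto the ketone/alkene is avoided, and the only base-labile centre (C6, α to the ketone) already holds the thermodynamic all-equatorial arrangement.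

**Compound list**
1 | 2,4-dihydroxybenzaldehyde | O=Cc1ccc(O)cc1O | starting material
2 | allyl bromide | C=CCBr | starting material
3 | 2,4-bis(allyloxy)benzaldehyde | O=Cc1ccc(OCC=C)cc1OCC=C | intermediate
4 | 2',4'-dihydroxyacetophenone | CC(=O)c1ccc(O)cc1O | starting material
5 | 1-[4-(allyloxy)-2-hydroxyphenyl]ethan-1-one | CC(=O)c1ccc(OCC=C)cc1O | intermediate
6 | (E)-1-[4-(allyloxy)-2-hydroxyphenyl]-3-[2,4-bis(allyloxy)phenyl]prop-2-en-1-one | O=C(/C=C/c1ccc(OCC=C)cc1OCC=C)c1ccc(OCC=C)cc1O | intermediate
7 | 5-bromo-2,4-dihydroxybenzaldehyde | O=Cc1cc(Br)c(O)cc1O | starting material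
8 | acetic anhydride | CC(=O)OC(C)=O | starting material
9 | 4-bromo-6-formyl-1,3-phenylene diacetate | CC(=O)Oc1cc(OC(C)=O)c(C=O)cc1Br | intermediate
10 | 2-methyl-3-buten-2-ol | C=CC(C)(C)O | starting material
11 | 4-formyl-6-[(E)-3-hydroxy-3-methylbut-1-en-1-yl]-1,3-phenylene diacetate | CC(=O)Oc1cc(OC(C)=O)c(C=O)cc1/C=C/C(C)(C)O | intermediate
12 | 4-formyl-6-[(E)-3-methylbuta-1,3-dien-1-yl]-1,3-phenylene diacetate | C=C(C)/C=C/c1cc(C=O)c(OC(C)=O)cc1OC(C)=O | intermediate
13 | (1R,5S,6R) tri-O-allyl di-O-acetyl adduct (name in Step 7) | CC1=C[C@@H](c2cc(C=O)c(OC(C)=O)cc2OC(C)=O)[C@H](C(=O)c2ccc(OCC=C)cc2O)[C@@H](c2ccc(OCC=C)cc2OCC=C)C1 | intermediate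
14 | 5-[(1R,5S,6R)-6-(2,4-dihydroxybenzoyl)-5-(2,4-dihydroxyphenyl)-3-methylcyclohex-2-en-1-yl]-2,4-dihydroxybenzaldehyde | CC1=C[C@@H](c2cc(C=O)c(O)cc2O)[C@H](C(=O)c2ccc(O)cc2O)[C@@H](c2ccc(O)cc2O)C1 | target

**Totals**
- Total steps: 8.
- Longest linear sequence: 5 (7 → 9 → 11 → 12 → 13 → 14).

**Three steps most likely to fail, with fallbacks**
1. Step 7 (exo/endo ratio, ee, sense of induction, diene dimerisation, and a chalcone deactivated by its 2,4-dialkoxy ring). Fallback: run the cycloaddition racemically with silica-supported silver nanoparticles (or thermally), isolate the exo diastereomer, and resolve it by preparative chiral SFC/HPLC at the stage of 13.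
2. Step 6 (polymerisation or allylic chloride formation during dehydration; also covers a sluggish Step 5). Fallback: skip the Heck/dehydration pair and install the diene directly by Suzuki–Miyaura coupling of 9 with (E)-(3-methylbuta-1,3-dien-1-yl)boronic acid pinacol ester, made by hydroboration of 2-methyl-1-buten-3-yne with pinacolborane.
3. Step 8 (C-allylation of the resorcinol rings by π-allyl-Pd, or air oxidation of the polyphenolate). Fallback: change to an all-acetate protecting scheme: make 2,2',4,4'-tetrahydroxychalcone (via MOM ethers, Claisen–Schmidt, HCl/MeOH), selectively triacetylate to leave the chelated 2'-OH free, and finish with K2CO3/MeOH alone, with no Pd.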